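## Retrosynthetic overview

1. The target is the all-cis (2R,3R,4R) oxolane. It comes from its silyl ether and that from an all-cis γ-lactone in which only the lactone C=O must be reduced to CH2, so the C2–O bond and all three stereocentres are already in place.
2. The all-cis lactone comes from an (E)-3-benzylidene lactone by hydrogenation from the face opposite the two cis substituents (sets C4 of the target). That lactone comes from a cis-4,5-disubstituted lactone and veratraldehyde by aldol condensation.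
3. Key disconnection, C2–C3 of the target: a chiral carbene turns the β-carbon of a γ-silyloxy enal into a nucleophile (homoenolate), which attacks the carbonyl carbon of 3,4,5-trimethoxybenzaldehyde. This joins two normally electrophilic carbons, sets C2 and C3 (cis), and closes the lactone in the same operation.
4. The enal comes from an allyl silyl ether and crotonaldehyde by cross-metathesis.
5. Ring order: only one ring is built, the oxolane. It is formed as a γ-lactone in the annulation and kept to the end.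

**Assumption:** the enantiomer of the triazolium precatalyst can be chosen to give the (4R,5R) lactone 7.

## Route

Step 1
Reactants: 1 tert-butyldimethyl(prop-2-en-1-yloxy)silane; 2 (E)-but-2-enal (crotonaldehyde, 3 equiv)
Product: 3 (E)-4-[(tert-butyldimethylsilyl)oxy]but-2-enal
Conditions: second-generation Hoveyda–Grubbs catalyst RuCl2(H2IMes)(=CH-C6H4-2-OiPr) (2.5 mol %), CH2Cl2, 40 °C
Reagents that add atoms: none
Why: Olefin cross-metathesis of a terminal allyl ether with excess crotonaldehyde is a reliable E-selective route to γ-oxygenated enals, driven by loss of propene; no stereocentre is formed.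

Step 2
Reactants: 3 (E)-4-[(tert-butyldimethylsilyl)oxy]but-2-enal (added over 6 h); 4 3,4,5-trimethoxybenzaldehyde (2 equiv)
Product: 7 (4R,5R)-4-{[(tert-butyldimethylsilyl)oxy]methyl}-5-(3,4,5-trimethoxyphenyl)oxolan-2-one, via Breslow homoenolate adduct 5 (not isolated), via acylazolium alkoxide 6 (not isolated)
Conditions: cis-5a,10b-dihydro-2-(2,4,6-trimethylphenyl)-4H,6H-indeno[2,1-b][1,2,4]triazolo[4,3-d][1,4]oxazinium chloride (10 mol %, the antipode that gives the (4R,5R) lactone), DBU (15 mol %), LiCl (1.0 equiv), 4 Å MS, THF, 23 °C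
Reagents that add atoms: none
Why: Proposed new method: the triazolylidene (freed from its chloride salt by DBU) adds to the enal carbonyl and proton transfer gives dienaminol 5, whose β-carbon is now nucleophilic (homoenolate) and adds to the LiCl-activated carbonyl carbon of 4; tautomerisation to acylazolium 6 and O-acylation by the new alkoxide close the γ-lactone and release the free carbene back into the cycle, so C4 and C5 are set together in the C–C bond-forming transition state, cis by the kinetic preference of this annulation and in the absolute sense fixed by the aminoindanol backbone shielding one face of the homoenolate; the closest known reactions are the racemic carbene-catalysed enal plus aryl aldehyde cis-γ-butyrolactone annulation (homoenolate [3+2] annulation) and the enantioselective carbene/LiCl homoenolate annulation of enals with isatins.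

Step 3
Reactants: 7 (4R,5R)-4-{[(tert-butyldimethylsilyl)oxy]methyl}-5-(3,4,5-trimethoxyphenyl)oxolan-2-one; 8 3,4-dimethoxybenzaldehyde (veratraldehyde)
Product: 12 (3E,4R,5R)-4-{[(tert-butyldimethylsilyl)oxy]methyl}-3-(3,4-dimethoxybenzylidene)-5-(3,4,5-trimethoxyphenyl)oxolan-2-one, via lithium enolate 9 (not isolated), via lithium aldolate 10 (not isolated), via aldol mesylate 11 (not isolated)
Conditions: LiN(iPr)2 (1.1 equiv), THF, –78 °C; 8; then MsCl, –78 → 0 °C; then DBU, 0 → 23 °C
Reagents that add atoms: none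
Why: Aldol condensation (lactone enolate addition, mesylation, E1cB elimination) gives the conjugated (E)-alkylidene lactone; the two transient new centres are erased, and C4 and C5 are not enolisable so they stay intact.

Step 4
Reactants: 12 (3E,4R,5R)-4-{[(tert-butyldimethylsilyl)oxy]methyl}-3-(3,4-dimethoxybenzylidene)-5-(3,4,5-trimethoxyphenyl)oxolan-2-one
Product: 13 (3R,4R,5R)-4-{[(tert-butyldimethylsilyl)oxy]methyl}-3-(3,4-dimethoxybenzyl)-5-(3,4,5-trimethoxyphenyl)oxolan-2-one
Conditions: H2 (1 atm), 5% Rh/Al2O3, EtOAc, 23 °C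
Reagents that add atoms: none
Why: Heterogeneous syn-hydrogenation delivers hydrogen to the exocyclic alkene from the face opposite the cis C4 silyloxymethyl and C5 aryl groups, so the new C3–H is trans to them and the benzyl group ends up cis (all-cis, 3R); rhodium on alumina is chosen because it does not hydrogenolyse the benzylic lactone C–O bond.

Step 5
Reactants: 13 (3R,4R,5R)-4-{[(tert-butyldimethylsilyl)oxy]methyl}-3-(3,4-dimethoxybenzyl)-5-(3,4,5-trimethoxyphenyl)oxolan-2-one
Product: 15 tert-butyl{[(2R,3R,4R)-4-(3,4-dimethoxybenzyl)-2-(3,4,5-trimethoxyphenyl)oxolan-3-yl]methoxy}dimethylsilane, via aluminium lactolate 14 (not isolated)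
Conditions: iBu2AlH (1.2 equiv), CH2Cl2, –78 °C; then Et3SiH (5 equiv), BF3·OEt2 (3 equiv), –78 → –40 °C
Reagents that add atoms: none
Why: iBu2AlH stops at the tetrahedral lactolate 14 at –78 °C, BF3·OEt2 ionises it to the cyclic oxocarbenium ion and Et3SiH reduces that (ionic hydrogenation, lactone-to-cyclic-ether deoxygenation); the carbonyl carbon becomes CH2, no stereocentre is touched, and the low temperature avoids ionising the benzylic C2–O bond.

Step 6
Reactants: 15 tert-butyl{[(2R,3R,4R)-4-(3,4-dimethoxybenzyl)-2-(3,4,5-trimethoxyphenyl)oxolan-3-yl]methoxy}dimethylsilane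
Product: 16 [(2R,3R,4R)-4-(3,4-dimethoxybenzyl)-2-(3,4,5-trimethoxyphenyl)oxolan-3-yl]methanol
Conditions: Bu4NF (1.2 equiv), THF, 0 → 23 °C
Reagents that add atoms: none
Why: Fluoride-mediated desilylation cleaves the primary silyl ether under non-acidic conditions that cannot epimerise the benzylic ether centre.

## Compound list

1 | tert-butyldimethyl(prop-2-en-1-yloxy)silane | C=CCO[Si](C)(C)C(C)(C)C | starting material
2 | (E)-but-2-enal (crotonaldehyde) | C/C=C/C=O | starting material
3 | (E)-4-[(tert-butyldimethylsilyl)oxy]but-2-enal | O=C/C=C/CO[Si](C)(C)C(C)(C)C | intermediate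
4 | 3,4,5-trimethoxybenzaldehyde | COc1cc(C=O)cc(OC)c1OC | starting material
5 | Breslow homoenolate adduct: dienaminol of 3 bound through its former carbonyl carbon to C3 of the cis-fused N-mesityl triazolylidene, (E)-alkene kept (catalyst drawn without its configuration here and in 6) | Cc1cc(C)c(c(C)c1)N1N=C2COC3Cc4ccccc4C3N2C1=C(O)/C=C/CO[Si](C)(C)C(C)(C)C | intermediate (not isolated)
6 | acylazolium alkoxide: zwitterion with (3R,4R)-3-(silyloxymethyl)-4-oxido-4-(3,4,5-trimethoxyphenyl)butanoyl group on C3 of the triazolium | [O-][C@@H](c1cc(OC)c(OC)c(OC)c1)[C@@H](CO[Si](C)(C)C(C)(C)C)CC(=O)c1n2C3c4ccccc4CC3OCc2n[n+]1-c1c(C)cc(C)cc1C | intermediate (not isolated)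
7 | (4R,5R)-4-{[(tert-butyldimethylsilyl)oxy]methyl}-5-(3,4,5-trimethoxyphenyl)oxolan-2-one (4,5-cis) | O=C1C[C@H](CO[Si](C)(C)C(C)(C)C)[C@H](c2cc(OC)c(OC)c(OC)c2)O1 | intermediate
8 | 3,4-dimethoxybenzaldehyde (veratraldehyde) | COc1ccc(C=O)cc1OC | starting material
9 | lithium (4R,5R)-4-{[(tert-butyldimethylsilyl)oxy]methyl}-5-(3,4,5-trimethoxyphenyl)-4,5-dihydrofuran-2-olate (enolate of 7) | C1=C([O-])O[C@@H](c2cc(OC)c(OC)c(OC)c2)[C@H]1CO[Si](C)(C)C(C)(C)C.[Li+] | intermediate (not isolated)
10 | lithium aldolate: 7 bearing a (3,4-dimethoxyphenyl)(oxido)methyl group at C3, epimer mixture at the two new centres | COc1ccc(C([O-])C2C(=O)O[C@@H](c3cc(OC)c(OC)c(OC)c3)[C@H]2CO[Si](C)(C)C(C)(C)C)cc1OC.[Li+] | intermediate (not isolated)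
11 | aldol mesylate: methanesulfonate of the alcohol of 10, epimer mixture at the two new centres | COc1ccc(C(OS(C)(=O)=O)C2C(=O)O[C@@H](c3cc(OC)c(OC)c(OC)c3)[C@H]2CO[Si](C)(C)C(C)(C)C)cc1OC | intermediate (not isolated)
12 | (3E,4R,5R)-4-{[(tert-butyldimethylsilyl)oxy]methyl}-3-(3,4-dimethoxybenzylidene)-5-(3,4,5-trimethoxyphenyl)oxolan-2-one | COc1ccc(/C=C2/C(=O)O[C@@H](c3cc(OC)c(OC)c(OC)c3)[C@H]2CO[Si](C)(C)C(C)(C)C)cc1OC | intermediate
13 | (3R,4R,5R)-4-{[(tert-butyldimethylsilyl)oxy]methyl}-3-(3,4-dimethoxybenzyl)-5-(3,4,5-trimethoxyphenyl)oxolan-2-one (all-cis) | COc1ccc(C[C@H]2C(=O)O[C@@H](c3cc(OC)c(OC)c(OC)c3)[C@H]2CO[Si](C)(C)C(C)(C)C)cc1OC | intermediate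
14 | aluminium lactolate: diisobutylaluminium alkoxide of the lactol of 13, anomer mixture | COc1ccc(C[C@H]2C(O[Al](CC(C)C)CC(C)C)O[C@@H](c3cc(OC)c(OC)c(OC)c3)[C@H]2CO[Si](C)(C)C(C)(C)C)cc1OC | intermediate (not isolated)
15 | tert-butyl{[(2R,3R,4R)-4-(3,4-dimethoxybenzyl)-2-(3,4,5-trimethoxyphenyl)oxolan-3-yl]methoxy}dimethylsilane (all-cis) | COc1ccc(C[C@H]2CO[C@@H](c3cc(OC)c(OC)c(OC)c3)[C@H]2CO[Si](C)(C)C(C)(C)C)cc1OC | intermediate
16 | [(2R,3R,4R)-4-(3,4-dimethoxybenzyl)-2-(3,4,5-trimethoxyphenyl)oxolan-3-yl]methanol (all-cis) | COc1ccc(C[C@H]2CO[C@@H](c3cc(OC)c(OC)c(OC)c3)[C@H]2CO)cc1OC | target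

## Step count and risks

Total steps: 6. Longest linear sequence: 6 (1 → 3 → 7 → 12 → 13 → 15 → 16).

**Most likely to fail, 1: step 2 (carbene annulation).** Enantioselective versions of this annulation are established for activated ketones, not for a simple aryl aldehyde, so the ee and the cis:trans ratio are uncertain. The enal can also self-annulate, and the homoenolate can expel silanolate from its γ-carbon. The fallback sets out from 4 and comes back at 7, replacing the catalytic step by an auxiliary-controlled anti-aldol. (R)-4-Benzyl-1,3-oxazolidin-2-one is acylated (n-BuLi, methyl 4-chloro-4-oxobutanoate) to methyl 4-[(4R)-4-benzyl-2-oxo-1,3-oxazolidin-3-yl]-4-oxobutanoate F1. F1 and 4 under MgCl2 (10 mol %), Et3N and Me3SiCl in EtOAc give the silylated anti-aldol adduct methyl (3S,4R)-3-{[(4R)-4-benzyl-2-oxo-1,3-oxazolidin-3-yl]carbonyl}-4-(3,4,5-trimethoxyphenyl)-4-[(trimethylsilyl)oxy]butanoate F2; the anti relation is what maps onto the cis lactone. LiOH/H2O2 in THF–H2O followed by acidification removes the auxiliary, the silyl group and the methyl ester and lactonises to the cis acid (2R,3S)-5-oxo-2-(3,4,5-trimethoxyphenyl)oxolane-3-carboxylic acid F3. BH3·SMe2 reduces the acid but not the lactone to (4R,5R)-4-(hydroxymethyl)-5-(3,4,5-trimethoxyphenyl)oxolan-2-one F4, which is silylated at once (tert-butyldimethylsilyl chloride, imidazole) to 7.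

**Most likely to fail, 2: step 4 (hydrogenation).** Facial selectivity may be incomplete, and the exocyclic alkene may migrate into the ring or the electron-rich arenes may be reduced on rhodium. The fallback sets out from 7 and comes back at 13, bypassing the benzylidene altogether. The enolate of 7 (LiN(SiMe3)2, THF, –78 °C) is alkylated with 3,4-dimethoxybenzyl bromide anti to the C4 substituent, giving the 3,4-trans lactone (3S,4R,5R)-4-{[(tert-butyldimethylsilyl)oxy]methyl}-3-(3,4-dimethoxybenzyl)-5-(3,4,5-trimethoxyphenyl)oxolan-2-one F5. Deprotonation with LiN(iPr)2 gives lithium (4R,5R)-4-{[(tert-butyldimethylsilyl)oxy]methyl}-3-(3,4-dimethoxybenzyl)-5-(3,4,5-trimethoxyphenyl)-4,5-dihydrofuran-2-olate F6. Kinetic protonation at –78 °C with 2,6-di-tert-butyl-4-methylphenol, again anti to the C4 substituent, inverts C3 and gives 13.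

**Most likely to fail, 3: step 5 (one-pot lactone-to-ether reduction).** BF3·OEt2 may ionise the benzylic C2–O bond (epimerisation to the 2,3-trans isomer or reductive ring opening), the silyl ether may be lost, or the veratryl ring may trap the oxocarbenium ion. The fallback sets out from 13 and comes back at 15 without any Lewis acid. LiAlH4 (THF, 0 °C) opens the lactone to (1R,2R,3R)-2-{[(tert-butyldimethylsilyl)oxy]methyl}-3-(3,4-dimethoxybenzyl)-1-(3,4,5-trimethoxyphenyl)butane-1,4-diol F7. Selective sulfonylation of the primary hydroxyl (TsCl, pyridine, DMAP) gives (2R,3R,4R)-3-{[(tert-butyldimethylsilyl)oxy]methyl}-2-(3,4-dimethoxybenzyl)-4-hydroxy-4-(3,4,5-trimethoxyphenyl)butyl 4-methylbenzenesulfonate F8. On warming, the benzylic hydroxyl displaces the tosylate (5-exo-tet, C2–O never broken, so C2 is retained) to give 15.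

## Further compounds

F1 | step 2 | methyl 4-[(4R)-4-benzyl-2-oxo-1,3-oxazolidin-3-yl]-4-oxobutanoate | COC(=O)CCC(=O)N1[C@H](Cc2ccccc2)COC1=O
F2 | step 2 | methyl (3S,4R)-3-{[(4R)-4-benzyl-2-oxo-1,3-oxazolidin-3-yl]carbonyl}-4-(3,4,5-trimethoxyphenyl)-4-[(trimethylsilyl)oxy]butanoate | C[Si](C)(C)O[C@@H](c1cc(OC)c(OC)c(OC)c1)[C@@H](C(=O)N1[C@H](Cc2ccccc2)COC1=O)CC(=O)OC
F3 | step 2 | (2R,3S)-5-oxo-2-(3,4,5-trimethoxyphenyl)oxolane-3-carboxylic acid | C1C(=O)O[C@@H](c2cc(OC)c(OC)c(OC)c2)[C@H]1C(O)=O
F4 | step 2 | (4R,5R)-4-(hydroxymethyl)-5-(3,4,5-trimethoxyphenyl)oxolan-2-one | C1C(=O)O[C@@H](c2cc(OC)c(OC)c(OC)c2)[C@H]1CO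
F5 | step 4 | (3S,4R,5R)-4-{[(tert-butyldimethylsilyl)oxy]methyl}-3-(3,4-dimethoxybenzyl)-5-(3,4,5-trimethoxyphenyl)oxolan-2-one | COc1ccc(C[C@@H]2C(=O)O[C@@H](c3cc(OC)c(OC)c(OC)c3)[C@H]2CO[Si](C)(C)C(C)(C)C)cc1OC
F6 | step 4 | lithium (4R,5R)-4-{[(tert-butyldimethylsilyl)oxy]methyl}-3-(3,4-dimethoxybenzyl)-5-(3,4,5-trimethoxyphenyl)-4,5-dihydrofuran-2-olate | COc1ccc(CC2=C([O-])O[C@@H](c3cc(OC)c(OC)c(OC)c3)[C@H]2CO[Si](C)(C)C(C)(C)C)cc1OC.[Li+]
F7 | step 5 | (1R,2R,3R)-2-{[(tert-butyldimethylsilyl)oxy]methyl}-3-(3,4-dimethoxybenzyl)-1-(3,4,5-trimethoxyphenyl)butane-1,4-diol | COc1ccc(C[C@@H](CO)[C@H](CO[Si](C)(C)C(C)(C)C)[C@@H](O)c2cc(OC)c(OC)c(OC)c2)cc1OC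
F8 | step 5 | (2R,3R,4R)-3-{[(tert-butyldimethylsilyl)oxy]methyl}-2-(3,4-dimethoxybenzyl)-4-hydroxy-4-(3,4,5-trimethoxyphenyl)butyl 4-methylbenzenesulfonate | COc1ccc(C[C@@H](COS(=O)(=O)c2ccc(C)cc2)[C@H](CO[Si](C)(C)C(C)(C)C)[C@@H](O)c2cc(OC)c(OC)c(OC)c2)cc1OC
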